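**Retrosynthetic overview**

- The strategy rests on the C6 oxygen lying five ring atoms from the 1(10)-E olefin (C6–C7–C8–C9–C10=C1) with the 4,5-Z olefin directly attached to C6. This is the retron of an anionic oxy-Cope shift, so the ten-membered ring is a ring-expanded 1-(2-alkoxyvinyl)-6-isopropenylcyclohex-2-en-1-ol (C6 = carbinol carbon, C7=C8 = vinyl group, C10=C9 = isopropenyl group, C3–C4=C5 = oxygenated edge of cis-carveol).
- Disconnections, backwards: 1,10-oxirane (peracid); C8 ester (epoxyangelic acid from a Sharpless epoxidation) and C3 isobutyrate; C13 (Mannich/elimination); lactone C6–O; C7–C11 (enolate plus bromoacetate); C8–C9 formed with C6–C1 cleaved ([3,3] shift); C6–C7 (vinylcerium plus an enone from (S)-carvone).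
- Ring order: the cyclohexene of carvone is carried to the key step, expanded to the ten-membered carbocycle, then the γ-lactone is closed, the preformed side-chain oxirane is attached at O8, and the 1,10-oxirane is made last.

Key step: step 7

Remark: germacranolide numbering is used (C1–C10 carbocycle, C11–C13 lactone arm, C14 on C10, C15 on C4), and the target is read from the SMILES as (1R,3S,6R,7R,8R,10R) with a (2S,3S)-2,3-dimethyloxirane-2-carboxylate on O8.

**Route**

Step 1
Reactants: 1 (S)-(+)-carvone
Product: 2 (1S,5S)-cis-carveol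
Conditions: NaBH4, CeCl3·7H2O, MeOH, 0 °C
Reagents that add atoms: none
Why: Luche 1,2-reduction of the enone, in which hydride adds axially to the half-chair carrying an equatorial isopropenyl group, so the new carbinol centre (1S) should form cis to the isopropenyl group.

Step 2
Reactants: 2 (1S,5S)-cis-carveol
Product: 3 (1S,5S)-cis-carveol tert-butyldimethylsilyl ether
Conditions: TBSCl, imidazole, DMF, rt
Reagents that add atoms: tert-butyldimethylsilyl chloride, CC(C)(C)[Si](C)(C)Cl
Why: Imidazole-promoted silyl ether formation on a secondary allylic alcohol, which touches no stereocentre.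

Step 3
Reactants: 3 (1S,5S)-cis-carveol tert-butyldimethylsilyl ether
Product: 4 (4S,6S)-4-(tert-butyldimethylsilyloxy)-3-methyl-6-(prop-1-en-2-yl)cyclohex-2-en-1-one
Conditions: t-BuOOH (aq.), Rh2(cap)4 (dirhodium tetracaprolactamate, cat.), ClCH2CH2Cl, 40 °C
Reagents that add atoms: tert-butyl hydroperoxide, CC(C)(C)OO
Why: Dirhodium-catalysed allylic C–H oxidation (tert-butylperoxyl radical abstracts a hydrogen from the only allylic ring CH2 and the mixed peroxide collapses to the enone) should give the enone under neutral conditions that leave the now α-carbonyl isopropenyl centre, already in its preferred cis relation to the silyloxy group, unchanged.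

Step 4
Reactants: 5 ethyl vinyl ether, 6 4-methoxybenzyl alcohol
Product: 7 4-methoxybenzyl vinyl ether
Conditions: Hg(OAc)2 (cat.), 5 in excess as solvent, reflux; then K2CO3
Reagents that add atoms: none
Why: Hg(OAc)2-catalysed transfer vinylation (transetherification) of a primary alcohol, driven by the large excess of the vinyl donor.

Step 5
Reactants: 7 4-methoxybenzyl vinyl ether
Product: 9 (Z)-1-bromo-2-(4-methoxybenzyloxy)ethene, via dibromide 8 (not isolated)
Conditions: Br2, CH2Cl2, −78 °C; then i-Pr2NEt, −78 °C to reflux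
Reagents that add atoms: bromine, BrBr
Why: Electrophilic bromine addition to the enol ether followed by amine-induced dehydrobromination (loss of the acetal-type bromide through the oxocarbenium ion and of a proton from the CH2Br carbon) should give the β-bromovinyl ether, with the Z isomer favoured as for the known ethyl analogue (cis preference of 1,2-diheteroatom-substituted ethenes).

Step 6
Reactants: 4 (4S,6S)-4-(tert-butyldimethylsilyloxy)-3-methyl-6-(prop-1-en-2-yl)cyclohex-2-en-1-one, 9 (Z)-1-bromo-2-(4-methoxybenzyloxy)ethene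
Product: 12 (1S,4S,6S)-4-(tert-butyldimethylsilyloxy)-1-[(Z)-2-(4-methoxybenzyloxy)ethenyl]-3-methyl-6-(prop-1-en-2-yl)cyclohex-2-en-1-ol, via vinyllithium 10 (not isolated), via organocerium 11 (not isolated)
Conditions: 9, t-BuLi (2 equiv), Et2O, −78 °C; CeCl3, THF, −78 °C; then 4, −78 °C; aq. NH4Cl
Reagents that add atoms: none
Why: Bromine–lithium exchange with retention of the Z geometry, transmetalation to the weakly basic organocerium and 1,2-addition to the enolisable enone, the nucleophile entering anti to the adjacent isopropenyl group and the cis silyloxy group so that the carbinol centre (1S) carries the two alkenyl groups trans.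

Step 7
Reactants: 12 (1S,4S,6S)-4-(tert-butyldimethylsilyloxy)-1-[(Z)-2-(4-methoxybenzyloxy)ethenyl]-3-methyl-6-(prop-1-en-2-yl)cyclohex-2-en-1-ol, 13 methyl bromoacetate
Product: 16 methyl (3S,7R,8R,1(10)E,4Z)-3-(tert-butyldimethylsilyloxy)-8-(4-methoxybenzyloxy)-6-oxo-13-norgermacra-1(10),4-dien-12-oate, via potassium alkoxide 14 (not isolated), via potassium enolate 15 (not isolated)
Conditions: KH, 18-crown-6, THF, 0 to 25 °C; then 13, −78 to −40 °C; aq. NaH2PO4/Na2HPO4 (pH 7)
Reagents that add atoms: none
Why: KH/18-crown-6 converts 12 into the alkoxide 14, whose 3-oxido-1,5-diene (C8=C7–C6(O−)–C1–C10=C9) undergoes the anionic oxy-Cope [3,3] shift, forming C8–C9 and breaking C6–C1 to give the cross-conjugated potassium enolate 15, which is then C-alkylated at C7 by methyl bromoacetate (SN2); the closest known reaction type is the anionic oxy-Cope ring expansion of trans-1-alkenyl-2-isopropenylcyclohexanols to (E)-cyclodec-5-enone enolates with electrophilic trapping in the same flask. No ring is closed by cyclisation: the ten-membered carbocycle arises by four-atom ring expansion of the cyclohexene as the new C8–C9 bond replaces the C6–C1 bond. C8 is set in the chair transition state, where the ring bonds C6–C5 and C1–C2 are equatorial (forced by the trans-diequatorial alkenyl groups of 12), the oxide and H1 are axial and the Z enol ether places the 4-methoxybenzyloxy group axial on C8, so suprafacial bonding to C9 should give 8R together with the 1(10)-E olefin and the enolate in which O6 and C8 are cis. C7 is set in the alkylation, because in the enolate as delivered the C8–O bond lies in the enolate plane (K+ bridged between O6 and O8) and the new C8–C9 bond stands perpendicular to it, so the bromoacetate should approach the opposite, outer face (7R). The step needs chair rather than boat topology, C- rather than O-alkylation and no β-elimination of the C8 alkoxide; these are secured respectively by the trans relation of the alkenyl groups with the defined Z geometry, by the soft SN2 electrophile at low temperature, and by the in-plane C8–O bond of the chelated enolate, which is not aligned with the π system.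

Step 8
Reactants: 16 methyl (3S,7R,8R,1(10)E,4Z)-3-(tert-butyldimethylsilyloxy)-8-(4-methoxybenzyloxy)-6-oxo-13-norgermacra-1(10),4-dien-12-oate
Product: 18 (3S,6R,7R,8R,1(10)E,4Z)-3-(tert-butyldimethylsilyloxy)-8-(4-methoxybenzyloxy)-13-norgermacra-1(10),4-dien-12,6-olide, via hydroxy ester 17 (not isolated)
Conditions: NaBH4, CeCl3·7H2O, MeOH, −78 °C; then DBU (cat.), PhMe, rt
Reagents that add atoms: none
Why: Luche 1,2-reduction followed by base-catalysed lactonisation (5-exo-trig acyl substitution on the methyl ester), in which hydride is expected to enter the C6 carbonyl on the face opposite the C7 acetate arm (Felkin-type torsional control with the C7–C8 bond near the carbonyl plane), giving the 6R alcohol whose oxygen is gauche to C11 and closes the trans-fused γ-lactone.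

Step 9
Reactants: 18 (3S,6R,7R,8R,1(10)E,4Z)-3-(tert-butyldimethylsilyloxy)-8-(4-methoxybenzyloxy)-13-norgermacra-1(10),4-dien-12,6-olide
Product: 20 11-(dimethylaminomethyl) lactone (13-dimethylamino-11,13-dihydro derivative of 22, C11 epimers), via lithium enolate 19 (not isolated)
Conditions: LiN(i-Pr)2, THF, −78 °C; then Me2N=CH2 iodide (Eschenmoser's salt), −78 °C to rt
Reagents that add atoms: N,N-dimethylmethyleneiminium iodide (Eschenmoser's salt), C[N+](C)=C.[I-]
Why: Mannich aminomethylation of the lactone enolate at C11, the only acidic position left and one with no β-leaving group, the C11 configuration being irrelevant because this carbon becomes sp2 in the next step.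

Step 10
Reactants: 20 11-(dimethylaminomethyl) lactone
Product: 22 (3S,6R,7R,8R,1(10)E,4Z)-3-(tert-butyldimethylsilyloxy)-8-(4-methoxybenzyloxy)germacra-1(10),4,11(13)-trien-12,6-olide, via ammonium iodide 21 (not isolated)
Conditions: MeI, MeOH, rt; then aq. NaHCO3, CH2Cl2, rt
Reagents that add atoms: none
Why: Exhaustive N-methylation and Hofmann-type (E1cB) loss of trimethylamine should give the exocyclic α-methylene lactone without affecting any stereocentre.

Step 11
Reactants: 22 (3S,6R,7R,8R,1(10)E,4Z)-3-(tert-butyldimethylsilyloxy)-8-(4-methoxybenzyloxy)germacra-1(10),4,11(13)-trien-12,6-olide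
Product: 23 (3S,6R,7R,8R,1(10)E,4Z)-3-hydroxy-8-(4-methoxybenzyloxy)germacra-1(10),4,11(13)-trien-12,6-olide
Conditions: TBAF, AcOH, THF, 0 °C to rt
Reagents that add atoms: none
Why: Fluoride desilylation buffered with acetic acid should cleave the secondary silyl ether without conjugate addition to the methylene lactone or acid-induced transannular cyclisation of the 1(10),4-diene, the 4-methoxybenzyl ether being stable.

Step 12
Reactants: 23 (3S,6R,7R,8R,1(10)E,4Z)-3-hydroxy-8-(4-methoxybenzyloxy)germacra-1(10),4,11(13)-trien-12,6-olide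
Product: 24 (3S,6R,7R,8R,1(10)E,4Z)-3-(2-methylpropanoyloxy)-8-(4-methoxybenzyloxy)germacra-1(10),4,11(13)-trien-12,6-olide
Conditions: (i-PrCO)2O, Et3N, DMAP (cat.), CH2Cl2, 0 °C to rt
Reagents that add atoms: isobutyric anhydride, CC(C)C(=O)OC(=O)C(C)C
Why: DMAP-catalysed acyl transfer to the allylic C3 alcohol proceeds at oxygen and so retains the C3 configuration.

Step 13
Reactants: 24 (3S,6R,7R,8R,1(10)E,4Z)-3-(2-methylpropanoyloxy)-8-(4-methoxybenzyloxy)germacra-1(10),4,11(13)-trien-12,6-olide
Product: 25 (3S,6R,7R,8R,1(10)E,4Z)-8-hydroxy-3-(2-methylpropanoyloxy)germacra-1(10),4,11(13)-trien-12,6-olide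
Conditions: DDQ, CH2Cl2/aq. NaH2PO4/Na2HPO4 (pH 7), 0 °C
Reagents that add atoms: none
Why: Oxidative cleavage of the 4-methoxybenzyl ether by DDQ (benzylic hydride abstraction, then hydrolysis of the oxocarbenium ion) should free the C8 hydroxyl while the esters, the methylene lactone and the trisubstituted olefins stay intact under buffered conditions.

Step 14
Reactants: 26 angelic acid
Product: 27 methyl angelate
Conditions: MeI, K2CO3, DMF, rt
Reagents that add atoms: iodomethane, CI
Why: Carboxylate O-alkylation (SN2) under mild base avoids the acid- or heat-induced isomerisation of the Z double bond to the tiglate.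

Step 15
Reactants: 27 methyl angelate
Product: 28 (Z)-2-methylbut-2-en-1-ol
Conditions: i-Bu2AlH, CH2Cl2, −78 to 0 °C; aq. potassium sodium tartrate
Reagents that add atoms: none
Why: 1,2-Reduction of the conjugated ester by the aluminium hydride should give the allylic alcohol with the Z geometry intact.

Step 16
Reactants: 28 (Z)-2-methylbut-2-en-1-ol
Product: 29 [(2R,3S)-2,3-dimethyloxiran-2-yl]methanol
Conditions: Ti(Oi-Pr)4 (cat.), D-(−)-diisopropyl tartrate, t-BuOOH, 4 Å molecular sieves, CH2Cl2, −20 °C
Reagents that add atoms: tert-butyl hydroperoxide, CC(C)(C)OO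
Why: Sharpless asymmetric epoxidation, in which the D-(−)-tartrate–titanium complex attacks the enantioface opposite to the one taken with L-(+)-tartrate (which gives 2S epoxy alcohols), so that syn oxygen transfer to the Z olefin should set both centres as (2R,3S) with CH2OH and the C3 methyl cis.

Step 17
Reactants: 29 [(2R,3S)-2,3-dimethyloxiran-2-yl]methanol
Product: 30 (2S,3S)-2,3-dimethyloxirane-2-carboxylic acid (epoxyangelic acid)
Conditions: TEMPO (cat.), PhI(OAc)2, MeCN/H2O, rt
Reagents that add atoms: water, O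
Why: Oxoammonium (TEMPO) oxidation in aqueous acetonitrile takes the primary alcohol through the aldehyde hydrate to the acid without opening the oxirane, the C2 descriptor changing from R to S only because CO2H outranks C3.

Step 18
Reactants: 25 (3S,6R,7R,8R,1(10)E,4Z)-8-hydroxy-3-(2-methylpropanoyloxy)germacra-1(10),4,11(13)-trien-12,6-olide, 30 (2S,3S)-2,3-dimethyloxirane-2-carboxylic acid
Product: 32 (3S,6R,7R,8R,1(10)E,4Z)-8-[(2S,3S)-2,3-dimethyloxirane-2-carbonyloxy]-3-(2-methylpropanoyloxy)germacra-1(10),4,11(13)-trien-12,6-olide, via mixed anhydride 31 (not isolated)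
Conditions: 30, 2,4,6-Cl3C6H2COCl, Et3N, PhMe, rt; then 25, DMAP, PhMe, rt
Reagents that add atoms: none
Why: Yamaguchi esterification, in which DMAP attacks the less shielded glycidic carbonyl of the mixed anhydride and the acylpyridinium acylates the hindered C8 alcohol at oxygen, retaining C8 and leaving the oxirane untouched.

Step 19
Reactants: 32 (3S,6R,7R,8R,1(10)E,4Z)-8-[(2S,3S)-2,3-dimethyloxirane-2-carbonyloxy]-3-(2-methylpropanoyloxy)germacra-1(10),4,11(13)-trien-12,6-olide
Product: 33 CNP0117882.1, (1R,3S,6R,7R,8R,10R,4Z)-1,10-epoxy-8-[(2S,3S)-2,3-dimethyloxirane-2-carbonyloxy]-3-(2-methylpropanoyloxy)germacra-4,11(13)-dien-12,6-olide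
Conditions: mCPBA, NaHCO3, CH2Cl2, 0 °C
Reagents that add atoms: 3-chloroperoxybenzoic acid, OOC(=O)c1cccc(Cl)c1
Why: Prilezhaev epoxidation of the isolated trisubstituted 1(10)-E olefin, the most electron-rich alkene (the 4,5-olefin carries two allylic acyloxy groups and the methylene lactone is electron-poor), where syn addition keeps the trans relation of C2 and C9 and attack on the outer face of the olefin, whose inner face looks across the ring at C6, should give the 1R,10R oxirane.

**Compound list**

1 | (S)-(+)-carvone | CC1=CC[C@H](C(C)=C)CC1=O | starting material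
2 | (1S,5S)-cis-carveol | CC1=CC[C@H](C(C)=C)C[C@@H]1O | intermediate
3 | (1S,5S)-cis-carveol tert-butyldimethylsilyl ether | CC1=CC[C@H](C(C)=C)C[C@@H]1O[Si](C)(C)C(C)(C)C | intermediate
4 | (4S,6S)-4-(tert-butyldimethylsilyloxy)-3-methyl-6-(prop-1-en-2-yl)cyclohex-2-en-1-one | CC1=CC(=O)[C@H](C(C)=C)C[C@@H]1O[Si](C)(C)C(C)(C)C | intermediate
5 | ethyl vinyl ether | C=COCC | starting material
6 | 4-methoxybenzyl alcohol | OCc1ccc(OC)cc1 | starting material
7 | 4-methoxybenzyl vinyl ether | C=COCc1ccc(OC)cc1 | intermediate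
8 | 1,2-dibromo-1-(4-methoxybenzyloxy)ethane (racemic, not isolated) | BrCC(Br)OCc1ccc(OC)cc1 | intermediate
9 | (Z)-1-bromo-2-(4-methoxybenzyloxy)ethene | Br/C=C\OCc1ccc(OC)cc1 | intermediate
10 | (Z)-2-(4-methoxybenzyloxy)ethenyllithium (not isolated) | [Li]/C=C\OCc1ccc(OC)cc1 | intermediate
11 | dichloro[(Z)-2-(4-methoxybenzyloxy)ethenyl]cerium (not isolated) | Cl[Ce](Cl)/C=C\OCc1ccc(OC)cc1 | intermediate
12 | (1S,4S,6S)-4-(tert-butyldimethylsilyloxy)-1-[(Z)-2-(4-methoxybenzyloxy)ethenyl]-3-methyl-6-(prop-1-en-2-yl)cyclohex-2-en-1-ol (vinyl trans to isopropenyl) | CC1=C[C@@](O)(/C=C\OCc2ccc(OC)cc2)[C@H](C(C)=C)C[C@@H]1O[Si](C)(C)C(C)(C)C | intermediate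
13 | methyl bromoacetate | BrCC(=O)OC | starting material
14 | potassium alkoxide of 12 (not isolated) | [K+].CC1=C[C@@]([O-])(/C=C\OCc2ccc(OC)cc2)[C@H](C(C)=C)C[C@@H]1O[Si](C)(C)C(C)(C)C | intermediate
15 | potassium C6–C7 enolate of the (3S,8R,1(10)E,4Z)-cyclodecadienone (not isolated) | [K+].C/C1=C/C([O-])=C/[C@H](OCc2ccc(OC)cc2)C/C(C)=C/C[C@@H]1O[Si](C)(C)C(C)(C)C | intermediate
16 | methyl (3S,7R,8R,1(10)E,4Z)-3-(tert-butyldimethylsilyloxy)-8-(4-methoxybenzyloxy)-6-oxo-13-norgermacra-1(10),4-dien-12-oate | COC(=O)C[C@H]1C(=O)/C=C(/C)[C@@H](O[Si](C)(C)C(C)(C)C)C/C=C(\C)C[C@H]1OCc2ccc(OC)cc2 | intermediate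
17 | methyl (3S,6R,7S,8R,1(10)E,4Z)-3-(tert-butyldimethylsilyloxy)-6-hydroxy-8-(4-methoxybenzyloxy)-13-norgermacra-1(10),4-dien-12-oate (not isolated; C7 geometry as in 16) | COC(=O)C[C@H]1[C@H](O)/C=C(/C)[C@@H](O[Si](C)(C)C(C)(C)C)C/C=C(\C)C[C@H]1OCc2ccc(OC)cc2 | intermediate
18 | (3S,6R,7R,8R,1(10)E,4Z)-3-(tert-butyldimethylsilyloxy)-8-(4-methoxybenzyloxy)-13-norgermacra-1(10),4-dien-12,6-olide (trans-fused γ-lactone) | C1C(=O)O[C@@H]2/C=C(/C)[C@@H](O[Si](C)(C)C(C)(C)C)C/C=C(\C)C[C@@H](OCc3ccc(OC)cc3)[C@@H]12 | intermediate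
19 | lithium enolate of lactone 18 (not isolated) | C1=C([O-])O[C@@H]2/C=C(/C)[C@@H](O[Si](C)(C)C(C)(C)C)C/C=C(\C)C[C@@H](OCc3ccc(OC)cc3)[C@@H]12.[Li+] | intermediate
20 | 11-(dimethylaminomethyl) lactone (C11 epimers) | CN(C)CC1C(=O)O[C@@H]2/C=C(/C)[C@@H](O[Si](C)(C)C(C)(C)C)C/C=C(\C)C[C@@H](OCc3ccc(OC)cc3)[C@@H]12 | intermediate
21 | 11-(trimethylammoniomethyl) lactone iodide (not isolated) | C[N+](C)(C)CC1C(=O)O[C@@H]2/C=C(/C)[C@@H](O[Si](C)(C)C(C)(C)C)C/C=C(\C)C[C@@H](OCc3ccc(OC)cc3)[C@@H]12.[I-] | intermediate
22 | (3S,6R,7R,8R,1(10)E,4Z)-3-(tert-butyldimethylsilyloxy)-8-(4-methoxybenzyloxy)germacra-1(10),4,11(13)-trien-12,6-olide | C=C1C(=O)O[C@@H]2/C=C(/C)[C@@H](O[Si](C)(C)C(C)(C)C)C/C=C(\C)C[C@@H](OCc3ccc(OC)cc3)[C@@H]12 | intermediate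
23 | (3S,6R,7R,8R,1(10)E,4Z)-3-hydroxy-8-(4-methoxybenzyloxy)germacra-1(10),4,11(13)-trien-12,6-olide | C=C1C(=O)O[C@@H]2/C=C(/C)[C@@H](O)C/C=C(\C)C[C@@H](OCc3ccc(OC)cc3)[C@@H]12 | intermediate
24 | (3S,6R,7R,8R,1(10)E,4Z)-3-(2-methylpropanoyloxy)-8-(4-methoxybenzyloxy)germacra-1(10),4,11(13)-trien-12,6-olide | C=C1C(=O)O[C@@H]2/C=C(/C)[C@@H](OC(=O)C(C)C)C/C=C(\C)C[C@@H](OCc3ccc(OC)cc3)[C@@H]12 | intermediate
25 | (3S,6R,7R,8R,1(10)E,4Z)-8-hydroxy-3-(2-methylpropanoyloxy)germacra-1(10),4,11(13)-trien-12,6-olide | C=C1C(=O)O[C@@H]2/C=C(/C)[C@@H](OC(=O)C(C)C)C/C=C(\C)C[C@@H](O)[C@@H]12 | intermediate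
26 | angelic acid [(Z)-2-methylbut-2-enoic acid] | C/C=C(/C)C(=O)O | starting material
27 | methyl angelate | C/C=C(/C)C(=O)OC | intermediate
28 | (Z)-2-methylbut-2-en-1-ol | C/C=C(/C)CO | intermediate
29 | [(2R,3S)-2,3-dimethyloxiran-2-yl]methanol | OC[C@@]1(C)O[C@H]1C | intermediate
30 | (2S,3S)-2,3-dimethyloxirane-2-carboxylic acid | OC(=O)[C@@]1(C)O[C@H]1C | intermediate
31 | (2S,3S)-2,3-dimethyloxirane-2-carboxylic 2,4,6-trichlorobenzoic anhydride (not isolated) | O=C(OC(=O)[C@@]1(C)O[C@H]1C)c1c(Cl)cc(Cl)cc1Cl | intermediate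
32 | (3S,6R,7R,8R,1(10)E,4Z)-8-[(2S,3S)-2,3-dimethyloxirane-2-carbonyloxy]-3-(2-methylpropanoyloxy)germacra-1(10),4,11(13)-trien-12,6-olide | C=C1C(=O)O[C@@H]2/C=C(/C)[C@@H](OC(=O)C(C)C)C/C=C(\C)C[C@@H](OC(=O)[C@@]3(C)O[C@H]3C)[C@@H]12 | intermediate
33 | CNP0117882.1 | C=C1C(=O)O[C@@H]2/C=C(/C)[C@@H](OC(=O)C(C)C)C[C@H]3O[C@]3(C)C[C@@H](OC(=O)[C@@]3(C)O[C@H]3C)[C@@H]12 | target

**Step count and risks**

Total step count: 19. Longest linear sequence: 13 steps (steps 1, 2, 3, 6, 7, 8, 9, 10, 11, 12, 13, 18, 19, from (S)-carvone).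

Steps most likely to fail:

Step 7. The potassium enolate may lose the C8 alkoxide by β-elimination at the temperature the [3,3] shift needs. It may also be O-alkylated, be quenched by proton transfer from the bromoacetate, or be alkylated with eroded facial selectivity at C7. The fallback sets out from dienol 12 and separates the rearrangement from the C–C bond formation. After the oxy-Cope shift the enolate 15 is silylated at −78 °C (Me3SiCl, Et3N) to the isolable (3S,8R)-trimethylsilyl dienol ether F1. MeLi in THF at −78 °C then cleaves the enol silane to the lithium enolate F2, a tighter, O8-chelated ion pair that is much less prone to E1cB loss. F2 is C-alkylated with 13 in THF/DMPU at −78 to −30 °C, and the route is rejoined at keto ester 16.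

Step 8. Hydride may be delivered to the C6 carbonyl face syn to the acetate arm if the ring reacts through the conformer left by the rearrangement, in which that face is the peripheral one; the result would be the wrong C6 configuration. The fallback sets out from keto ester 16 and inverts C6 instead of relying on substrate control. The 6S alcohol from the same Luche reduction, the 6-epi hydroxy ester F3, is not lactonised but subjected to Mitsunobu inversion (4-nitrobenzoic acid, PPh3, diisopropyl azodicarboxylate, THF, 0 °C) to give the 6R 4-nitrobenzoate F4. K2CO3 in MeOH removes the nitrobenzoate to give hydroxy ester 17, which closes as in the main route, and the route is rejoined at lactone 18.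

Step 19. Peracid may attack the other face of the 1(10)-olefin if the E-olefin has turned through the ring in the lactone-bridged conformer, or the 4,5-olefin may compete. The fallback sets out from diester 32 and replaces substrate control by reagent control. It is a Shi epoxidation with the fructose-derived chiral ketone antipode whose spiro transition state matches the 1R,10R face (KHSO5, K2CO3, MeCN/dimethoxymethane/aqueous buffer, 0 °C), which is selective for the electron-rich trisubstituted E-olefin. It leads directly to target 33 and makes no new compound (F0).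

**Further compounds**

F1 | step 7 | (3S,8R,1(10)E,4Z)-3-(tert-butyldimethylsilyloxy)-8-(4-methoxybenzyloxy)-6-(trimethylsilyloxy) dienol ether of the cyclodecadienone | C/C1=C/C(O[Si](C)(C)C)=C/[C@H](OCc2ccc(OC)cc2)C/C(C)=C/C[C@@H]1O[Si](C)(C)C(C)(C)C
F2 | step 7 | lithium C6–C7 enolate of the (3S,8R,1(10)E,4Z)-cyclodecadienone | [Li+].C/C1=C/C([O-])=C/[C@H](OCc2ccc(OC)cc2)C/C(C)=C/C[C@@H]1O[Si](C)(C)C(C)(C)C
F3 | step 8 | methyl (3S,6S,8R,1(10)E,4Z)-3-(tert-butyldimethylsilyloxy)-6-hydroxy-8-(4-methoxybenzyloxy)-13-norgermacra-1(10),4-dien-12-oate (6-epimer of 17) | COC(=O)C[C@H]1[C@@H](O)/C=C(/C)[C@@H](O[Si](C)(C)C(C)(C)C)C/C=C(\C)C[C@H]1OCc2ccc(OC)cc2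
F4 | step 8 | 6R 4-nitrobenzoate of hydroxy ester 17 | COC(=O)C[C@H]1[C@H](OC(=O)c2ccc(cc2)[N+](=O)[O-])/C=C(/C)[C@@H](O[Si](C)(C)C(C)(C)C)C/C=C(\C)C[C@H]1OCc2ccc(OC)cc2
F0 | step 19 | none | none
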